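**Retrosynthetic overview**

1. Ring A is the six-membered acyl-dione ring, ring B the cyclopentanone with the bridging ketone, ring C the gem-dimethylcyclopentane. The C(OH)Me2 group is made last, by double methyl addition to an enol δ-lactone (lactone C=O becomes the carbinol carbon, lactone O becomes the ring-A enol oxygen).
2. Rings B and C are cut together by a retro-(3+2) across the bridging ketone. This removes the bonds from the CH2–CH unit to the methyl-bearing bridgehead and to the spiro carbon, and leads back to a flat aromatic 3,4-dihydrocoumarin with a 2-methylbut-3-en-2-yl group at C3. Forward: two-electron oxidation gives a 2-siloxyallyl cation that the vinyl group traps.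
3. The dihydrocoumarin (its C3 is the only stereocentre set by a reagent) comes from an ortho-quinone methide and an acyl imidazole by carbene-catalysed enantioselective (4+2) annulation.
4. The quinone methide precursor comes from 2-methylphloroglucinol by Friedel–Crafts acylation, mono-silylation and Mannich reaction/quaternisation.
5. Order of ring formation: ring A bought as the arene → temporary lactone ring → rings B and C in one operation → lactone ring opened.

Assumption: the enol tautomers of the 2-acyl-1,3-dione are treated as one compound; tricycle locants follow tricyclo[5.3.1.0^1,5]undecane, and locants C3, C4a, C5, C6, C8, C8a in steps 5 and 6 are chromanone locants of compound 10. The route is a paper design and has not been run.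

**Step 1**
Reactants: 1 2-methylbenzene-1,3,5-triol; 2 2-methylpropanoyl chloride
Product: 3 1-(2,4,6-trihydroxy-3-methylphenyl)-2-methylpropan-1-one
Conditions: AlCl3 (3.5 equiv), PhNO2, 0 to 50 °C; ice/aq HCl
Reagents that add atoms: none
Why: Friedel–Crafts acylation; the two free ring positions of 1 are equivalent and the first acyl group deactivates the ring towards a second, so one ketone forms and no stereocentre is involved.

**Step 2**
Reactants: 3 1-(2,4,6-trihydroxy-3-methylphenyl)-2-methylpropan-1-one
Product: 4 1-[4-[tert-butyl(dimethyl)silyl]oxy-2,6-dihydroxy-3-methylphenyl]-2-methylpropan-1-one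
Conditions: TBSCl (1.05 equiv), imidazole (2.2 equiv), DMF, −20 to 0 °C
Reagents that add atoms: tert-butyl(chloro)dimethylsilane (TBSCl) CC(C)(C)[Si](C)(C)Cl
Why: Selective O-silylation; the hydroxyl para to the ketone is the only one that cannot hydrogen-bond to the carbonyl, so one equivalent of TBSCl at low temperature goes there (the usual 4-O selectivity of 2,4,6-trihydroxyaryl ketones), which blocks the hydroxyl that would otherwise compete in the lactonisation of step 5.

**Step 3**
Reactants: 4 1-[4-[tert-butyl(dimethyl)silyl]oxy-2,6-dihydroxy-3-methylphenyl]-2-methylpropan-1-one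
Product: 6 [[2-[tert-butyl(dimethyl)silyl]oxy-4,6-dihydroxy-3-methyl-5-(2-methylpropanoyl)phenyl]methyl]trimethylazanium iodide, via Mannich base 5 (not isolated)
Conditions: CH2=NMe2+ I− (1.2 equiv), CH2Cl2, 0 °C to rt; aq NaHCO3 wash; then MeI (5 equiv), acetone, rt
Reagents that add atoms: N,N-dimethylmethylideneammonium iodide (Eschenmoser's salt) C=[N+](C)C.[I-]; iodomethane CI
Why: Mannich aminomethylation at the only unsubstituted ring carbon (ortho/para to three oxygens), then Menshutkin quaternisation of the benzylic amine, which is much faster than O-methylation of the base-free, hydrogen-bonded phenols; no stereocentre.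

**Step 4**
Reactants: 7 3,3-dimethylpent-4-enoic acid
Product: 8 1-(imidazol-1-yl)-3,3-dimethylpent-4-en-1-one
Conditions: CDI (1.1 equiv), CH2Cl2, rt, 1 h; cold water wash, dry, concentrate
Reagents that add atoms: 1,1'-carbonyldiimidazole O=C(n1ccnc1)n1ccnc1
Why: CDI activation of a carboxylic acid (acyl imidazole formation), driven by loss of CO2; no stereocentre.

**Step 5**
Reactants: 6 [[2-[tert-butyl(dimethyl)silyl]oxy-4,6-dihydroxy-3-methyl-5-(2-methylpropanoyl)phenyl]methyl]trimethylazanium iodide; 8 1-(imidazol-1-yl)-3,3-dimethylpent-4-en-1-one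
Product: 10 (3R)-5-[tert-butyl(dimethyl)silyl]oxy-7-hydroxy-6-methyl-3-(2-methylbut-3-en-2-yl)-8-(2-methylpropanoyl)-3,4-dihydrochromen-2-one, via ortho-quinone methide 9 (not isolated)
Conditions: (5aR,10bS)-2-(2,4,6-trimethylphenyl)-5a,10b-dihydro-4H,6H-indeno[2,1-b][1,2,4]triazolo[4,3-d][1,4]oxazin-2-ium tetrafluoroborate (10 mol%; its antipode if the first run gives the 3S lactone), Cs2CO3 (2.2 equiv), 4 Å MS, THF, −20 °C to rt
Reagents that add atoms: none
Why: Carbene-catalysed formal (4+2) annulation of an ortho-quinone methide with an acyl imidazole: carbonate releases 9 from 6 by loss of NMe3, the chiral carbene turns 8 into a catalyst-bound enolate that adds to the methide CH2 on one face (setting C3 as R), and the phenoxide then closes the lactone, which can only form on the oxygen next to the acyl-bearing carbon because the other ortho oxygen is silylated.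

**Step 6**
Reactants: 10 (3R)-5-[tert-butyl(dimethyl)silyl]oxy-7-hydroxy-6-methyl-3-(2-methylbut-3-en-2-yl)-8-(2-methylpropanoyl)-3,4-dihydrochromen-2-one
Product: 12 (1R,3R,5S,7R)-4,4,7-trimethyl-9-(2-methylpropanoyl)-8,11-dioxotricyclo[5.3.1.0^1,5]undec-9-ene-3,10-carbolactone (C3–C(=O)–O–C10), via siloxyallyl cation 11 (not isolated)
Conditions: PhI(OCOCF3)2 (1.1 equiv), (CF3)2CHOH, 5 mM, −20 to 0 °C; aq NaHCO3 work-up
Reagents that add atoms: none
Why: Proposed new method: PhI(OCOCF3)2 binds the free phenol of 10 and leaves as PhI, giving the two-electron-oxidised phenoxenium ion 11, which is a 2-siloxyallyl cation over C4a–C5(OSi)–C6; the pseudo-axial C3 substituent holds its vinyl group over this unit, so in one asynchronous (3+2) event the terminal CH2 bonds to C6 (the Markovnikov-consistent leading bond) and the internal CH bonds to C4a, forming rings C and B together, and loss of the silyl group from the silyloxycarbenium ion gives the bridging ketone; the closest known reaction types are the oxidative-dearomatisation-induced (5+2)/(3+2) cycloadditions of phenols with tethered alkenes that give cedrane-type bicyclo[3.2.1]octanones and the (3+2) cycloadditions of 2-siloxyallyl cations with alkenes; stereocontrol is geometric, since the alkene reaches C4a only from the face of the C3 substituent while the lactone stays fused at C4a–C8a, so the R centre fixes the spiro carbon, the ring-fusion CH and the methyl-bearing bridgehead as in the target, and closure onto C6 rather than C8 is favoured because C8 carries the acyl group and is flanked by the poorer acyloxy donor.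

**Step 7**
Reactants: 12 (1R,3R,5S,7R)-4,4,7-trimethyl-9-(2-methylpropanoyl)-8,11-dioxotricyclo[5.3.1.0^1,5]undec-9-ene-3,10-carbolactone
Product: 14 (1S,3R,5S,7S)-8-hydroxy-3-(2-hydroxypropan-2-yl)-4,4,7-trimethyl-9-(2-methylpropanoyl)tricyclo[5.3.1.0^1,5]undec-8-ene-10,11-dione, via methyl ketone 13 (not isolated)
Conditions: MeMgBr (3 equiv), CeCl3 (3 equiv), THF, −78 to −20 °C; aq NH4Cl, then dilute HCl to pH 3
Reagents that add atoms: methylmagnesium bromide C[Mg]Br
Why: Double Grignard (organocerium) addition to an ester: the enol-lactone carbonyl is a vinylogous anhydride and the most electrophilic carbonyl, the first addition expels the ring-A trione enolate (which shields the three conjugated carbonyls as an anion) to give 13, and the second addition gives the tertiary alkoxide, while the bridging ketone sits between two quaternary carbons and next to the gem-dimethyl group; no stereocentre is touched.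

**Compound list**

1 | 2-methylbenzene-1,3,5-triol | Cc1c(O)cc(O)cc1O | starting material
2 | 2-methylpropanoyl chloride | CC(C)C(Cl)=O | starting material
3 | 1-(2,4,6-trihydroxy-3-methylphenyl)-2-methylpropan-1-one | CC(C)C(=O)c1c(O)cc(O)c(C)c1O | intermediate
4 | 1-[4-[tert-butyl(dimethyl)silyl]oxy-2,6-dihydroxy-3-methylphenyl]-2-methylpropan-1-one | CC(C)C(=O)c1c(O)cc(O[Si](C)(C)C(C)(C)C)c(C)c1O | intermediate
5 | 1-[4-[tert-butyl(dimethyl)silyl]oxy-3-[(dimethylamino)methyl]-2,6-dihydroxy-5-methylphenyl]-2-methylpropan-1-one (Mannich base) | CC(C)C(=O)c1c(O)c(CN(C)C)c(O[Si](C)(C)C(C)(C)C)c(C)c1O | intermediate (not isolated)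
6 | [[2-[tert-butyl(dimethyl)silyl]oxy-4,6-dihydroxy-3-methyl-5-(2-methylpropanoyl)phenyl]methyl]trimethylazanium iodide | CC(C)C(=O)c1c(O)c(C[N+](C)(C)C)c(O[Si](C)(C)C(C)(C)C)c(C)c1O.[I-] | intermediate
7 | 3,3-dimethylpent-4-enoic acid | C=CC(C)(C)CC(=O)O | starting material
8 | 1-(imidazol-1-yl)-3,3-dimethylpent-4-en-1-one | C=CC(C)(C)CC(=O)n1ccnc1 | intermediate
9 | 5-[tert-butyl(dimethyl)silyl]oxy-3-hydroxy-4-methyl-6-methylidene-2-(2-methylpropanoyl)cyclohexa-2,4-dien-1-one (ortho-quinone methide) | CC(C)C(=O)C1=C(O)C(C)=C(O[Si](C)(C)C(C)(C)C)C(=C)C1=O | intermediate (not isolated)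
10 | (3R)-5-[tert-butyl(dimethyl)silyl]oxy-7-hydroxy-6-methyl-3-(2-methylbut-3-en-2-yl)-8-(2-methylpropanoyl)-3,4-dihydrochromen-2-one | CC(C)C(=O)c1c(O)c(C)c(O[Si](C)(C)C(C)(C)C)c2C[C@H](C(C)(C)C=C)C(=O)Oc12 | intermediate
11 | phenoxenium (2-siloxyallyl) cation of 10, charge shared by C4a, C6 and C8, 3R | CC(C)C(=O)C1=C2OC(=O)[C@@H](C(C)(C)C=C)CC2=C(O[Si](C)(C)C(C)(C)C)[C+](C)C1=O | intermediate (not isolated)
12 | (1R,3R,5S,7R)-4,4,7-trimethyl-9-(2-methylpropanoyl)-8,11-dioxotricyclo[5.3.1.0^1,5]undec-9-ene-3,10-carbolactone (enol δ-lactone; same spatial arrangement at all four centres as the target) | CC(C)C(=O)C=1C(=O)[C@]2(C)C[C@H]3C(C)(C)[C@H](C(=O)O4)C[C@@]3(C=14)C2=O | intermediate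
13 | (1S,3R,5S,7S)-3-acetyl-8-hydroxy-4,4,7-trimethyl-9-(2-methylpropanoyl)tricyclo[5.3.1.0^1,5]undec-8-ene-10,11-dione | CC(C)C(=O)C1=C(O)[C@]2(C)C[C@H]3C(C)(C)[C@H](C(C)=O)C[C@@]3(C1=O)C2=O | intermediate (not isolated)
14 | (1S,3R,5S,7S)-8-hydroxy-3-(2-hydroxypropan-2-yl)-4,4,7-trimethyl-9-(2-methylpropanoyl)tricyclo[5.3.1.0^1,5]undec-8-ene-10,11-dione (CNP0267234.2) | CC(C)C(=O)C1=C(O)[C@]2(C)C[C@H]3C(C)(C)[C@H](C(C)(C)O)C[C@@]3(C1=O)C2=O | target

**Step count and risks**

Total step count: 7. Longest linear sequence: 6 (steps 1, 2, 3, 5, 6, 7; step 4 is a one-step side branch).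

The three steps most likely to fail, in route order:

Step 5 (carbene-catalysed annulation). The free carbene, imidazole or trimethylamine can add to the quinone methide, and the enolate of a β-quaternary acyl donor is slow, so yield and ee may both suffer. The fallback sets out from 8 and 6 and comes back at 10, with the stereocentre set by an auxiliary instead of a catalyst. 8 acylates (4R)-4-benzyl-1,3-oxazolidin-2-one (n-BuLi, THF, −78 °C) to give the N-acyl oxazolidinone F1. Its sodium enolate (NaN(SiMe3)2, THF, −78 °C) is added to 9, released separately from 6 with NaN(SiMe3)2 (2 equiv). This gives the Michael adduct F2, in which the benzyl group shields one enolate face (Evans alkylation model, 2R). Catalytic DBU in THF then lets the neighbouring phenoxide expel the auxiliary and close the lactone to 10.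

Step 6 (oxidative (3+2) cycloaddition, the key step). The oxidised ring can instead lose a benzylic proton (dehydrogenation to the coumarin) or be captured by trifluoroacetate, and the terminal alkene is only a modest partner for the cation. The fallback sets out from 10 and comes back at 12, replacing the cycloaddition by two separate polar bond formations. N-iodosuccinimide in CH2Cl2/(CF3)2CHOH at −40 °C forms the iodonium ion of the vinyl group, and C4a attacks its internal carbon (5-exo, Markovnikov) to give the iodomethyl spirocyclic silyl enol ether F3. CsF with 18-crown-6 in MeCN then frees the enolate, which is C-alkylated by the CH2I group to close ring B and give 12. Only the epimer of F3 with CH2I over the silyl enol ether can close; the other is removed by chromatography.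

Step 7 (double methyl addition). The second equivalent may enolise 13 or attack the bridging ketone. The fallback sets out from 10 and comes back at 14, adding the methyl groups before the bridging ketone exists. MeMgBr/CeCl3 in THF opens the aryl lactone of 10 to the tertiary alcohol F4. Catalytic TsOH in CH2Cl2 closes the 2,2-dimethylchroman F5; only the free ortho hydroxyl can cyclise, so the tether again sits on the right oxygen. PhI(OCOCF3)2 in (CF3)2CHOH then effects the same (3+2) cycloaddition to the cyclic enol ether F6. LiOH in THF/water cleaves this vinylogous ester by addition–elimination to give 14.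

**Further compounds**

F1 | step 5 | (4R)-4-benzyl-3-(3,3-dimethylpent-4-enoyl)-1,3-oxazolidin-2-one | O=C1OC[C@@H](Cc2ccccc2)N1C(=O)CC(C)(C)C=C
F2 | step 5 | (4R)-4-benzyl-3-[(2R)-2-[[2-[tert-butyl(dimethyl)silyl]oxy-4,6-dihydroxy-3-methyl-5-(2-methylpropanoyl)phenyl]methyl]-3,3-dimethylpent-4-enoyl]-1,3-oxazolidin-2-one | O=C1OC[C@@H](Cc2ccccc2)N1C(=O)[C@H](Cc3c(O)c(C(=O)C(C)C)c(O)c(C)c3O[Si](C)(C)C(C)(C)C)C(C)(C)C=C
F3 | step 6 | iodomethyl spirocycle: 10 with C4a bonded to the internal vinyl carbon (new cyclopentane carrying CH2I), C7 as ketone, C5 silyl enol ether kept | CC(C)C(=O)C=1C(=O)C(C)=C(O[Si](C)(C)C(C)(C)C)[C@@]2(C[C@@H](C(=O)O3)C(C)(C)[C@@H]2CI)C=13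
F4 | step 7 | 1-[4-[tert-butyl(dimethyl)silyl]oxy-2,6-dihydroxy-3-[(2R)-2-(2-hydroxypropan-2-yl)-3,3-dimethylpent-4-enyl]-5-methylphenyl]-2-methylpropan-1-one | CC(C)C(=O)c1c(O)c(C)c(O[Si](C)(C)C(C)(C)C)c(C[C@@H](C(C)(C)O)C(C)(C)C=C)c1O
F5 | step 7 | 1-[(3R)-5-[tert-butyl(dimethyl)silyl]oxy-7-hydroxy-2,2,6-trimethyl-3-(2-methylbut-3-en-2-yl)-3,4-dihydro-2H-chromen-8-yl]-2-methylpropan-1-one | CC(C)C(=O)c1c(O)c(C)c(O[Si](C)(C)C(C)(C)C)c2C[C@H](C(C)(C)C=C)C(C)(C)Oc12
F6 | step 7 | cyclic enol ether: 12 with C(CH3)2 in place of the lactone C=O (C3–C(CH3)2–O–C10) | CC(C)C(=O)C=1C(=O)[C@]2(C)C[C@H]3C(C)(C)[C@H](C(C)(C)O4)C[C@@]3(C=14)C2=O
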